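Retrosynthesis: the three MOM ethers and the silyl ether are put back, ring C is cut at C2–C3 (carbenoid C–H insertion), the diazo carbon is traced to an acetyl group on C4a, the side chain is cut at C8–CH2 (Negishi coupling) and ring B is cut off at O1–C2 (Mitsunobu etherification).
Forward: a ring A acetophenone is iodinated at C8, O1 is benzylated with the ring B benzyl alcohol, the limonene-derived alkylzinc is coupled at C8, the acetyl group is turned into the diazomethyl ketone and ring C is closed last; one acid step then frees the four hydroxyl groups.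
Enabling feature: C2 carries O1 and is benzylic to ring B, so in the open precursor it is the CH2 of an O1-benzyl ether whose C–H bonds lie six atoms from a carbene at C3 next to the C4 carbonyl on C4a.
Stereochemistry: the side-chain centre is C4 of (R)-limonene, carried untouched from the commercial 1,2-oxide; C2 (S) is set in the ring closure by the chiral dirhodium carboxylate.

Key step: step 13

Assumption 1: compounds 1 and 12 are taken as catalogue compounds; 1 is the epoxide mixture made from (R)-limonene, and both epoxide diastereomers converge on 3.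
Assumption 2: the enantiomer of the tert-leucinate-derived catalyst that favours the (2S) configuration is the one used in step 13.

Step 1
Reactants: 1 (4R)-limonene 1,2-oxide (cis/trans mixture at the epoxide)
Product: 3 (3R)-6-oxo-3-(prop-1-en-2-yl)heptanal, via limonene-1,2-diol 2 (not isolated)
Conditions: H5IO6, THF/H2O, 0 °C to rt
Reagents that add atoms: water, O
Why: Acid-promoted hydration of either epoxide diastereomer to the trans-diol and Malaprade glycol cleavage open the ring between C1 and C2, while the isopropenyl group and the C4 centre (C3 of the chain) are not involved.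

Step 2
Reactants: 3 (3R)-6-oxo-3-(prop-1-en-2-yl)heptanal
Product: 4 (3R)-6-oxo-3-(prop-1-en-2-yl)heptanoic acid
Conditions: NaClO2, NaH2PO4, 2-methylbut-2-ene, t-BuOH/H2O, 0 °C to rt
Reagents that add atoms: sodium chlorite, [Na+].[O-]Cl=O
Why: Pinnick oxidation takes the aldehyde to the acid under buffered conditions, the methyl ketone is inert and the scavenger alkene removes HOCl before it can reach the isopropenyl group.

Step 3
Reactants: 4 (3R)-6-oxo-3-(prop-1-en-2-yl)heptanoic acid
Product: 5 (3R)-6-hydroxy-6-methyl-3-(prop-1-en-2-yl)heptanoic acid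
Conditions: MeMgBr (3 equiv), THF, −78 to 0 °C; aq. NH4Cl, dil. HCl to pH 3
Reagents that add atoms: methylmagnesium bromide, C[Mg]Br
Why: Grignard addition, in which the first equivalent forms the magnesium carboxylate that resists further attack, so that the methyl group adds only to the ketone and gives the tertiary alcohol of the side chain.

Step 4
Reactants: 5 (3R)-6-hydroxy-6-methyl-3-(prop-1-en-2-yl)heptanoic acid
Product: 7 (5S)-6-iodo-2-methyl-5-(prop-1-en-2-yl)hexan-2-ol, via Barton ester 6 (not isolated)
Conditions: N-hydroxypyridine-2-thione, DCC, DMAP (cat.), CH2Cl2, 0 °C, dark; then CHI3, hν (tungsten lamp), 20 °C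
Reagents that add atoms: iodoform, IC(I)I
Why: Barton decarboxylative iodination excises the carboxyl carbon, the primary radical taking iodine from CHI3 much faster than it can close onto the isopropenyl group, and the neighbouring stereocentre never becomes a radical, so its configuration is kept (the descriptor becomes S only because CH2I outranks isopropenyl).

Step 5
Reactants: 7 (5S)-6-iodo-2-methyl-5-(prop-1-en-2-yl)hexan-2-ol
Product: 8 triethyl{[(5S)-6-iodo-2-methyl-5-(prop-1-en-2-yl)hexan-2-yl]oxy}silane
Conditions: Et3SiOTf, 2,6-lutidine, CH2Cl2, −78 to 0 °C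
Reagents that add atoms: triethylsilyl trifluoromethanesulfonate, CC[Si](CC)(CC)OS(=O)(=O)C(F)(F)F
Why: Silylation with a silyl triflate is the standard way to cap a hindered tertiary alcohol, and the triethylsilyl ether hides the hydroxyl from the zinc reagent, the amide base and the carbenoid yet falls to mild acid at the end.

Step 6
Reactants: 9 2,4-dihydroxybenzaldehyde
Product: 10 2,4-bis(methoxymethoxy)benzaldehyde
Conditions: MOMCl (3 equiv), i-Pr2NEt, CH2Cl2, 0 to 40 °C
Reagents that add atoms: chloromethyl methyl ether, COCCl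
Why: Williamson-type O-alkylation of both phenols with the reactive α-chloro ether, excess reagent and warming carrying the hydrogen-bonded 2-hydroxyl through.

Step 7
Reactants: 10 2,4-bis(methoxymethoxy)benzaldehyde
Product: 11 [2,4-bis(methoxymethoxy)phenyl]methanol
Conditions: NaBH4, MeOH, 0 °C
Reagents that add atoms: none
Why: Borohydride reduction of an aryl aldehyde is fast and leaves the MOM acetals alone.

Step 8
Reactants: 12 1-(2,4-dihydroxy-6-methoxyphenyl)ethan-1-one
Product: 13 1-[2-hydroxy-6-methoxy-4-(methoxymethoxy)phenyl]ethan-1-one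
Conditions: MOMCl (1.1 equiv), K2CO3, acetone, 0 °C to rt
Reagents that add atoms: chloromethyl methyl ether, COCCl
Why: Chemoselective Williamson-type etherification, since the 4-hydroxyl para to the acetyl group is the more acidic and accessible one while the 2-hydroxyl is held in a hydrogen bond to the carbonyl oxygen and stays free as the future O1.

Step 9
Reactants: 13 1-[2-hydroxy-6-methoxy-4-(methoxymethoxy)phenyl]ethan-1-one
Product: 14 1-[2-hydroxy-3-iodo-6-methoxy-4-(methoxymethoxy)phenyl]ethan-1-one
Conditions: BnMe3N ICl2 (1.05 equiv), NaHCO3, CH2Cl2/MeOH, rt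
Reagents that add atoms: benzyltrimethylammonium dichloroiodate, C[N+](C)(C)Cc1ccccc1.Cl[I-]Cl
Why: Electrophilic aromatic iodination goes ortho to the free phenol, at the carbon between OH and OMOM (the future C8), as is the rule for 2-hydroxy-4,6-dialkoxyacetophenones, and the hydrogen carbonate buffer protects the MOM ether.

Step 10
Reactants: 14 1-[2-hydroxy-3-iodo-6-methoxy-4-(methoxymethoxy)phenyl]ethan-1-one; 11 [2,4-bis(methoxymethoxy)phenyl]methanol
Product: 15 1-[2-{[2,4-bis(methoxymethoxy)phenyl]methoxy}-3-iodo-6-methoxy-4-(methoxymethoxy)phenyl]ethan-1-one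
Conditions: PPh3, DIAD, THF, 0 °C to rt
Reagents that add atoms: none
Why: Mitsunobu etherification joins the acidic ortho-acyl phenol to the primary benzylic alcohol and avoids the unstable 2,4-dialkoxybenzyl halide, and the O1–CH2 group made here supplies the C–H bonds for the ring closure.

Step 11
Reactants: 8 triethyl{[(5S)-6-iodo-2-methyl-5-(prop-1-en-2-yl)hexan-2-yl]oxy}silane; 15 1-[2-{[2,4-bis(methoxymethoxy)phenyl]methoxy}-3-iodo-6-methoxy-4-(methoxymethoxy)phenyl]ethan-1-one
Product: 17 1-{2-{[2,4-bis(methoxymethoxy)phenyl]methoxy}-6-methoxy-4-(methoxymethoxy)-3-[(2R)-5-methyl-2-(prop-1-en-2-yl)-5-(triethylsilyloxy)hexyl]phenyl}ethan-1-one, via alkylzinc iodide 16 (not isolated)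
Conditions: 8, Zn dust, LiCl, BrCH2CH2Br (cat.), Me3SiCl (cat.), THF, 40 °C; then 15, Pd(OAc)2 (cat.), SPhos, THF, 25 to 50 °C
Reagents that add atoms: none
Why: Negishi coupling, in which zinc inserts into the primary C–I bond and the alkylzinc iodide, tolerant of the methyl ketone, couples with the di-ortho-alkoxy aryl iodide under a bulky biarylphosphine that speeds reductive elimination ahead of β-hydride loss, so the C8–CH2 bond forms without touching the adjacent stereocentre.

Step 12
Reactants: 17 1-{2-{[2,4-bis(methoxymethoxy)phenyl]methoxy}-6-methoxy-4-(methoxymethoxy)-3-[(2R)-5-methyl-2-(prop-1-en-2-yl)-5-(triethylsilyloxy)hexyl]phenyl}ethan-1-one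
Product: 19 2-diazo-1-{2-{[2,4-bis(methoxymethoxy)phenyl]methoxy}-6-methoxy-4-(methoxymethoxy)-3-[(2R)-5-methyl-2-(prop-1-en-2-yl)-5-(triethylsilyloxy)hexyl]phenyl}ethan-1-one, via trifluoroacetyl ketone 18 (not isolated)
Conditions: LiN(SiMe3)2, THF, −78 °C; CF3CO2CH2CF3; aq. NH4Cl; then MsN3, Et3N, H2O, MeCN, rt
Reagents that add atoms: methanesulfonyl azide, CS(=O)(=O)N=[N+]=[N-]
Why: Detrifluoroacetylative diazo transfer (Regitz type), in which the kinetic enolate of the methyl ketone is trifluoroacetylated and the activated 1,3-diketone takes the diazo group from the sulfonyl azide with loss of the trifluoroacetyl group, under conditions that spare ethers, acetals and the silyl ether.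

Step 13
Reactants: 19 2-diazo-1-{2-{[2,4-bis(methoxymethoxy)phenyl]methoxy}-6-methoxy-4-(methoxymethoxy)-3-[(2R)-5-methyl-2-(prop-1-en-2-yl)-5-(triethylsilyloxy)hexyl]phenyl}ethan-1-one
Product: 20 (2S)-2-[2,4-bis(methoxymethoxy)phenyl]-5-methoxy-7-(methoxymethoxy)-8-[(2R)-5-methyl-2-(prop-1-en-2-yl)-5-(triethylsilyloxy)hexyl]-2,3-dihydro-4H-chromen-4-one
Conditions: dirhodium tetrakis(N-phthaloyl-tert-leucinate), Rh2(PTTL)4 (divalent rhodium, 2 mol%, enantiomer giving 20), CH2Cl2, 0 °C to rt, slow addition of 19, high dilution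
Reagents that add atoms: none
Why: Loss of N2 from 19 at the dirhodium core gives an electrophilic keto carbenoid at C3, which takes one hydrogen of the O1–CH2–aryl group with hydride character while the C2–C3 bond forms in the same three-centre transition state and the catalyst is released. The closest known reaction is the enantioselective dirhodium carboxylate-catalysed C–H insertion of 2-alkoxyaryl diazomethyl ketones next to the ether oxygen, which gives 2-substituted chroman-4-ones. Ring C closes as a six-membered ring by 1,6-insertion (C3, C4, C4a, C8a, O1, C2), the five-membered alternative being excluded because that position is O1 itself. The C2 centre is set by the chiral pocket of the four phthaloyl-tert-leucinate ligands, which choose between the two diastereotopic benzylic hydrogens, the remote side-chain centre being expected to have little influence. The step needs insertion to outrun oxonium ylide formation at O1 with benzyl shift, insertion into the C5 methoxy group and cyclopropanation of the isopropenyl group. This is secured because the target C–H is activated by both O1 and the electron-rich ring B, O1 is a weakly basic aryl ether oxygen flanked by two ortho substituents, the methoxy C–H bonds are primary, and slow addition at high dilution suppresses bimolecular paths.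

Step 14
Reactants: 20 (2S)-2-[2,4-bis(methoxymethoxy)phenyl]-5-methoxy-7-(methoxymethoxy)-8-[(2R)-5-methyl-2-(prop-1-en-2-yl)-5-(triethylsilyloxy)hexyl]-2,3-dihydro-4H-chromen-4-one
Product: 21 (2S)-2-(2,4-dihydroxyphenyl)-7-hydroxy-8-[(2R)-5-hydroxy-5-methyl-2-(prop-1-en-2-yl)hexyl]-5-methoxy-2,3-dihydro-4H-chromen-4-one
Conditions: HCl (1 M) in MeOH/THF, rt
Reagents that add atoms: none
Why: Acid-catalysed methanolysis should cleave the three phenolic MOM acetals and the tertiary triethylsilyl ether in one operation, under conditions mild enough not to protonate the isopropenyl group or open ring C, so neither stereocentre is disturbed.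

Compound list
1 | (4R)-limonene 1,2-oxide, (4R)-1-methyl-4-(prop-1-en-2-yl)-7-oxabicyclo[4.1.0]heptane, cis/trans mixture at the epoxide | C=C(C)[C@@H]1CCC2(C)OC2C1 | starting material
2 | (1S,2S,4R)-limonene-1,2-diol (not isolated) | C=C(C)[C@@H]1CC[C@](C)(O)[C@@H](O)C1 | intermediate
3 | (3R)-6-oxo-3-(prop-1-en-2-yl)heptanal | C=C(C)[C@H](CCC(C)=O)CC=O | intermediate
4 | (3R)-6-oxo-3-(prop-1-en-2-yl)heptanoic acid | C=C(C)[C@H](CCC(C)=O)CC(=O)O | intermediate
5 | (3R)-6-hydroxy-6-methyl-3-(prop-1-en-2-yl)heptanoic acid | C=C(C)[C@H](CCC(C)(C)O)CC(=O)O | intermediate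
6 | 2-thioxopyridin-1(2H)-yl (3R)-6-hydroxy-6-methyl-3-(prop-1-en-2-yl)heptanoate, Barton ester (not isolated) | C=C(C)[C@H](CCC(C)(C)O)CC(=O)On1ccccc1=S | intermediate
7 | (5S)-6-iodo-2-methyl-5-(prop-1-en-2-yl)hexan-2-ol | C=C(C)[C@H](CCC(C)(C)O)CI | intermediate
8 | triethyl{[(5S)-6-iodo-2-methyl-5-(prop-1-en-2-yl)hexan-2-yl]oxy}silane | C=C(C)[C@H](CCC(C)(C)O[Si](CC)(CC)CC)CI | intermediate
9 | 2,4-dihydroxybenzaldehyde | O=Cc1ccc(O)cc1O | starting material
10 | 2,4-bis(methoxymethoxy)benzaldehyde | COCOc1ccc(C=O)c(OCOC)c1 | intermediate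
11 | [2,4-bis(methoxymethoxy)phenyl]methanol | COCOc1ccc(CO)c(OCOC)c1 | intermediate
12 | 1-(2,4-dihydroxy-6-methoxyphenyl)ethan-1-one | CC(=O)c1c(O)cc(O)cc1OC | starting material
13 | 1-[2-hydroxy-6-methoxy-4-(methoxymethoxy)phenyl]ethan-1-one | CC(=O)c1c(O)cc(OCOC)cc1OC | intermediate
14 | 1-[2-hydroxy-3-iodo-6-methoxy-4-(methoxymethoxy)phenyl]ethan-1-one | CC(=O)c1c(O)c(I)c(OCOC)cc1OC | intermediate
15 | 1-[2-{[2,4-bis(methoxymethoxy)phenyl]methoxy}-3-iodo-6-methoxy-4-(methoxymethoxy)phenyl]ethan-1-one | CC(=O)c1c(OC)cc(OCOC)c(I)c1OCc1ccc(OCOC)cc1OCOC | intermediate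
16 | iodo[(2S)-5-methyl-2-(prop-1-en-2-yl)-5-(triethylsilyloxy)hexyl]zinc (not isolated) | C=C(C)[C@H](CCC(C)(C)O[Si](CC)(CC)CC)C[Zn]I | intermediate
17 | 1-{2-{[2,4-bis(methoxymethoxy)phenyl]methoxy}-6-methoxy-4-(methoxymethoxy)-3-[(2R)-5-methyl-2-(prop-1-en-2-yl)-5-(triethylsilyloxy)hexyl]phenyl}ethan-1-one | C=C(C)[C@H](CCC(C)(C)O[Si](CC)(CC)CC)Cc1c(OCOC)cc(OC)c(C(C)=O)c1OCc1ccc(OCOC)cc1OCOC | intermediate
18 | 1-{2-{[2,4-bis(methoxymethoxy)phenyl]methoxy}-6-methoxy-4-(methoxymethoxy)-3-[(2R)-5-methyl-2-(prop-1-en-2-yl)-5-(triethylsilyloxy)hexyl]phenyl}-4,4,4-trifluorobutane-1,3-dione (not isolated) | C=C(C)[C@H](CCC(C)(C)O[Si](CC)(CC)CC)Cc1c(OCOC)cc(OC)c(C(=O)CC(=O)C(F)(F)F)c1OCc1ccc(OCOC)cc1OCOC | intermediate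
19 | 2-diazo-1-{2-{[2,4-bis(methoxymethoxy)phenyl]methoxy}-6-methoxy-4-(methoxymethoxy)-3-[(2R)-5-methyl-2-(prop-1-en-2-yl)-5-(triethylsilyloxy)hexyl]phenyl}ethan-1-one | C=C(C)[C@H](CCC(C)(C)O[Si](CC)(CC)CC)Cc1c(OCOC)cc(OC)c(C(=O)C=[N+]=[N-])c1OCc1ccc(OCOC)cc1OCOC | intermediate
20 | (2S)-2-[2,4-bis(methoxymethoxy)phenyl]-5-methoxy-7-(methoxymethoxy)-8-[(2R)-5-methyl-2-(prop-1-en-2-yl)-5-(triethylsilyloxy)hexyl]-2,3-dihydro-4H-chromen-4-one | C=C(C)[C@H](CCC(C)(C)O[Si](CC)(CC)CC)Cc1c(OCOC)cc(OC)c2c1O[C@H](c1ccc(OCOC)cc1OCOC)CC2=O | intermediate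
21 | (2S)-2-(2,4-dihydroxyphenyl)-7-hydroxy-8-[(2R)-5-hydroxy-5-methyl-2-(prop-1-en-2-yl)hexyl]-5-methoxy-2,3-dihydro-4H-chromen-4-one (CID44563198) | C=C(C)[C@H](CCC(C)(C)O)Cc1c(O)cc(OC)c2c1O[C@H](c1ccc(O)cc1O)CC2=O | target

Total step count: 14. Longest linear sequence: 9 steps (steps 1 to 5 and 11 to 14, from 1).

Steps most likely to fail

Step 13. Attack of O1 on the carbenoid followed by benzyl migration, insertion into the C5 methoxy group, or poor discrimination between the two benzylic hydrogens may take over. Ring C would then be closed at O1–C2 by conjugate addition instead. The fallback sets out from iodophenol 14. Negishi coupling of 14 itself with alkylzinc iodide 16 (Pd(OAc)2, SPhos, slow addition of the zinc reagent so that coupling outruns protonation by the phenol) should give 1-{2-hydroxy-6-methoxy-4-(methoxymethoxy)-3-[(2R)-5-methyl-2-(prop-1-en-2-yl)-5-(triethylsilyloxy)hexyl]phenyl}ethan-1-one F1. Claisen–Schmidt condensation of this ketone with aldehyde 10 (KOH, EtOH) should give (2E)-3-[2,4-bis(methoxymethoxy)phenyl]-1-{2-hydroxy-6-methoxy-4-(methoxymethoxy)-3-[(2R)-5-methyl-2-(prop-1-en-2-yl)-5-(triethylsilyloxy)hexyl]phenyl}prop-2-en-1-one F2. Diastereoselective intramolecular oxa-Michael addition of this 2'-hydroxychalcone under a quinine- or quinidine-derived bifunctional thiourea (pseudoenantiomer chosen for 2S) then returns to flavanone 20. If induction is poor, NaOAc in EtOH is used instead, the C2 epimers (diastereomers) are separated and the unwanted one is recycled through the chalcone.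

Step 11. Transmetalation to the di-ortho-substituted arylpalladium iodide may be slow, and β-hydride loss may give reduced arene and a diene. The bond would then be made by B-alkyl Suzuki–Miyaura coupling, setting out from iodide 8. Treatment with t-BuLi (2 equiv, Et2O, −78 °C) and then 9-methoxy-9-borabicyclo[3.3.1]nonane should give lithium 9-methoxy-9-[(2S)-5-methyl-2-(prop-1-en-2-yl)-5-(triethylsilyloxy)hexyl]-9-borabicyclo[3.3.1]nonan-9-uide F3. This borinate is coupled with aryl iodide 15 (PdCl2(dppf), K3PO4, DMF/THF, 50 °C) to return to ketone 17.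

Step 10. The hindered, hydrogen-bonded phenol may react slowly, and the electron-rich benzylic oxyphosphonium ion may ionise and be captured by the hydrazide. The fallback sets out from alcohol 11, which is converted to 1-(chloromethyl)-2,4-bis(methoxymethoxy)benzene F4 (MsCl, Et3N, LiCl, THF, 0 °C, used crude). Phenol 14 is then alkylated with this chloride in a Williamson ether synthesis (Cs2CO3, DMF, 25 °C) to return to ether 15.

Further compounds
F1 | step 13 | 1-{2-hydroxy-6-methoxy-4-(methoxymethoxy)-3-[(2R)-5-methyl-2-(prop-1-en-2-yl)-5-(triethylsilyloxy)hexyl]phenyl}ethan-1-one | C=C(C)[C@H](CCC(C)(C)O[Si](CC)(CC)CC)Cc1c(OCOC)cc(OC)c(C(C)=O)c1O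
F2 | step 13 | (2E)-3-[2,4-bis(methoxymethoxy)phenyl]-1-{2-hydroxy-6-methoxy-4-(methoxymethoxy)-3-[(2R)-5-methyl-2-(prop-1-en-2-yl)-5-(triethylsilyloxy)hexyl]phenyl}prop-2-en-1-one | C=C(C)[C@H](CCC(C)(C)O[Si](CC)(CC)CC)Cc1c(OCOC)cc(OC)c(C(=O)/C=C/c2ccc(OCOC)cc2OCOC)c1O
F3 | step 11 | lithium 9-methoxy-9-[(2S)-5-methyl-2-(prop-1-en-2-yl)-5-(triethylsilyloxy)hexyl]-9-borabicyclo[3.3.1]nonan-9-uide | [Li+].C=C(C)[C@H](CCC(C)(C)O[Si](CC)(CC)CC)C[B-]1(OC)C2CCCC1CCC2
F4 | step 10 | 1-(chloromethyl)-2,4-bis(methoxymethoxy)benzene | COCOc1ccc(CCl)c(OCOC)c1
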